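Start from a one-step world, where substrate meets partner and a single time constant tells how far a flask gets.

common to all: substrate 0.059 M
- Friday's: partner 0.083 M; temperature 50 °C; run made earlier
- alpha: partner 0.0413 M; temperature 50 °C; time 20 min
- theta: partner 0.0413 M; temperature −25 °C; time 20 min
- eta: partner 0.0413 M; temperature 25 °C; time 20 min
- gamma: partner 0.0413 M; temperature 0 °C; time 20 min

Friday's run (percent of the substrate charged)

| time / s | product / % | substrate / % |
|---|---|---|
| 15.0 | 2 | 89 |
| 40.0 | 12 | 69 |
| 80.0 | 18 | 49 |
| 120 | 26 | 37 |

(each reading ± 2 percentage points)

- which flask leads in amount of product, in percent of the substrate charged ("all alike" within 1.5 percentage points) (alpha / theta / eta / gamma / all alike)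
- how much product is there at the end, in percent of the substrate charged: alpha
- how much product is there at the end, in percent of the substrate charged: theta
- how much product is there at the end, in percent of the substrate charged: eta
- how much product is there at the end, in percent of the substrate charged: gamma

- the earlier runs were read with a standard deviation of 2 percentage points
- the earlier runs do not show what temperature does; that part of a forecast is a guess

Take that time constant from Friday's run. Between 15.0 s and 120 s substrate falls from 89% to 37%. Divide the logarithm of that ratio by the interval and by the partner charge, and read a rate constant of 0.101 /M/s, a reading with its scatter. At the last reading, product is 41.3% of the substrate lost. Multiply the constant by alpha's partner and invert to get a time constant of 4.01 min. Define the count of time constants as the window divided by the time constant, and work in its logarithm. Alpha's count is 4.99, or 0.698 in powers of ten. The runs do not show temperature, so borrow the forecast's guess of a factor 6 for each step down the flasks, from 50 °C to 25 °C to 0 °C to −25 °C, which is 0.778 of a decade.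

Now climb the ladder. In alpha the time constant is shorter than the 20 min window, so expect the flask to finish, capped by partner, the limiting reagent, at a conversion of 70.0%. In eta it is 24.0 min, longer than the window, with a count of 0.832, so expect eta caught midway. In gamma it is 144 min, with a count of 0.139. In theta it is 865 min, with a count of 0.0231. For these two, read the count as the fraction reacted. My reckoning puts alpha first, with about 28.9% product.

The forecast also names alpha, with 33% for alpha (range 23% to 50%), above my figure. It gives 19% for eta, 3% for gamma and 0.3% for theta, and says of Friday's run: “This fits a parallel side path better than a slow intermediate”.

The flasks give alpha as leader, with 29.8% in alpha, 14.0% in eta, 0.267% in gamma and 0% in theta, so the forecast has the right leader and its figures hold within the tolerance.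

    intermediate → decomposed reagent (k = 0.00260 /s, Ea = 80.0 kJ/mol)
    intermediate → product (k = 0.00150 /s, Ea = 89.0 kJ/mol)
    substrate + partner → intermediate (k = 0.0190 /M/s, Ea = 63.0 kJ/mol)
    (constants at 25 °C)

Set alpha's count of 4.99 beside its conversion of 68.8%, with partner down to 1.7% of its charge. Alpha's product stops at 29.8% because intermediate also turns into decomposed reagent; the same run without that turning gives 68.6%.

For a neighbour flask like theta but kept at −10 °C, part of a step above theta, multiply theta's count by the matching part of the forecast's factor, 2.93, to get a count of 0.0677, read as the fraction reacted. The computed neighbour flask keeps 96.9% of its substrate, with 3.00% intermediate and 0.0233% product.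

The runs are simulated from invented constants; scatter was added.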